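## Retrosynthetic overview

1. Numbering (labdane): ring A = C1–C5 and C10 (gem-dimethyl C4, methyl on C10); ring B = C5–C10; C17 = the CHO carbon on C8; side chain C11–C16 on C9.
2. Last bonds: selective 16-O-formylation; before it the enal from a C8 ketone (enol triflate, carbonylation) and the side chain by B-alkyl Suzuki–Miyaura coupling (C12–C13) of a C9-vinyl group with a (Z)-β-iodoenoate, which fixes the C13=C14 geometry.
3. H-5 and 6-OH come together from one hydroboration–oxidation of a C5=C6 alkene, from the face opposite the C10 methyl.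
4. Key disconnection C9–C10: ring B is closed onto the bought ring A (dihydro-β-ionone) by a Mn(OAc)3/Cu(OAc)2 oxidative radical cyclisation of a (+)-8-phenylmenthyl β-keto ester; this sets C10 (and C9) and leaves the C8 ketone, the C11 ester and the C5=C6 alkene.
5. Enabling feature: C9 lies between C8 and C11, so at the C8-ketone/C11-ester level it is the α-carbon of a β-keto ester (radical site); C10 is the far carbon of the tetrasubstituted ring A alkene C5=C10, reached 6-endo; the C5 radical has β-hydrogens only on C6, because C4 and C10 are quaternary.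

Key step: step 3

Assumption: (1S,2R,5S)-(+)-8-phenylmenthol is taken to shield the face of the chelated C9 radical that would lead to the mirror-image C10 configuration, by analogy with the known sense of induction of 8-phenylmenthyl glyoxylates and β-keto esters; if this system shows the opposite sense, the (1R,2S,5R)-(−)-enantiomer is used with no other change.

## Route

Step 1
Reactants: 1 dihydro-β-ionone
Product: 2 methyl β-keto ester (methyl 3-oxo-5-(2,6,6-trimethylcyclohex-1-en-1-yl)pentanoate)
Conditions: NaH (2.2 equiv), dimethyl carbonate, THF, reflux; AcOH quench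
Reagents that add atoms: dimethyl carbonate, COC(=O)OC
Why: Claisen-type C-acylation of the methyl-side sodium enolate by dimethyl carbonate is driven by irreversible deprotonation of the β-keto ester formed, so only the terminal methyl is carboxylated; no stereocenter is created.

Step 2
Reactants: 2 methyl β-keto ester; 3 (+)-8-phenylmenthol
Product: 4 (+)-8-phenylmenthyl β-keto ester
Conditions: DMAP (0.3 equiv), toluene, reflux, removal of MeOH
Reagents that add atoms: none
Why: DMAP-mediated transesterification of a β-keto ester (through its acylketene) accepts hindered secondary alcohols and is driven by distilling off methanol; the three stereocenters of the auxiliary are bought and untouched.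

Step 3
Reactants: 4 (+)-8-phenylmenthyl β-keto ester
Product: 6 bicyclic β-keto ester (C8 ketone, C9 ester cis to the C10 methyl, C5=C6 alkene), via cyclised C5 radical 5 (not isolated)
Conditions: Mn(OAc)3·2H2O (2.2 equiv), Cu(OAc)2·H2O (0.2 equiv), Yb(OTf)3 (1 equiv), CF3CH2OH, −5 °C → rt
Reagents that add atoms: none
Why: Mn(OAc)3 oxidises the Yb(OTf)3-chelated enol of the β-keto ester to an electrophilic C9 radical, which adds to C10 of the ring A C5=C10 alkene, and the tertiary C5 radical so formed is oxidised by Cu(OAc)2 through an organocopper species that loses a β-hydrogen. The closest known reaction type is the Mn(OAc)3/Cu(OAc)2 oxidative free-radical cyclisation of unsaturated β-keto esters, including its lanthanide-triflate-promoted 8-phenylmenthyl ester variant. Ring B closes in the 6-endo-trig mode through a chair transition state with the ketone carbonyl inside the new ring. C10 is controlled by the auxiliary, whose phenyl group covers one face of the planar chelated radical so that the alkene adds to the open face in the chair, and C9, which stays epimerisable between two carbonyls, settles with the ester equatorial and cis to the C10 methyl. The step needs 6-endo over 5-exo attack, secured by the ring-included carbonyl (cyclohexanone versus cyclopentanone) and by the quaternary C4 that shields C5, and it needs the new alkene at C5=C6 only, secured because the only β-hydrogens of the C5 radical are on C6.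

Step 4
Reactants: 6 bicyclic β-keto ester
Product: 7 C8 ethylene ketal
Conditions: ethylene glycol, TsOH·H2O (cat.), benzene, reflux (Dean–Stark)
Reagents that add atoms: ethylene glycol, OCCO
Why: Acid-catalysed dioxolane formation with azeotropic removal of water masks the C8 ketone before the borane and hydride steps, the hindered ester and the isolated C5=C6 alkene being inert; no stereocenter changes.

Step 5
Reactants: 7 C8 ethylene ketal
Product: 9 6-alcohol (H-5 and 6-OH cis to each other, both trans to the C10 methyl), via C6 alkylborane 8 (not isolated)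
Conditions: BH3·THF, THF, 0 °C → rt; then NaOH, H2O2, 0 °C → rt
Reagents that add atoms: hydrogen peroxide, OO
Why: Hydroboration–oxidation: boron adds to the less substituted C6 and hydrogen to C5 in a syn fashion from the face opposite the axial C10 methyl and the axial C4 methyl, which should set H-5 (trans ring fusion) and, after oxidation with retention, the equatorial 6-OH in one event under substrate control from C10.

Step 6
Reactants: 9 6-alcohol
Product: 10 6-O-TBS ether
Conditions: TBSOTf, 2,6-lutidine, CH2Cl2, −78 → 0 °C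
Reagents that add atoms: tert-butyldimethylsilyl trifluoromethanesulfonate, CC(C)(C)[Si](C)(C)OS(=O)(=O)C(F)(F)F
Why: Silyl ether formation with the silyl triflate succeeds on this hindered secondary alcohol and protects it through the oxidation, ylide and enolate steps.

Step 7
Reactants: 10 6-O-TBS ether
Product: 11 C11 primary alcohol
Conditions: LiAlH4, THF, 0 °C → reflux
Reagents that add atoms: none
Why: LiAlH4 ester reduction gives the C11 primary alcohol and releases the auxiliary for recovery, while ketal and silyl ether are inert.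

Step 8
Reactants: 11 C11 primary alcohol
Product: 12 C11 aldehyde
Conditions: Dess–Martin periodinane, CH2Cl2, 0 °C → rt
Reagents that add atoms: none
Why: Dess–Martin oxidation of the primary alcohol under non-basic conditions stops at the aldehyde and leaves the epimerisable C9 in its equatorial configuration.

Step 9
Reactants: 12 C11 aldehyde
Product: 13 C9-vinyl ketal
Conditions: Ph3PCH3Br, KOtBu, THF, 0 °C → rt
Reagents that add atoms: methyltriphenylphosphonium bromide, C[P+](c1ccccc1)(c1ccccc1)c1ccccc1.[Br-]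
Why: Wittig methylenation with the non-stabilised ylide converts the hindered aldehyde into the C11=C12 vinyl group, and the equatorial C9 configuration is the thermodynamic one and is retained.

Step 10
Reactants: 14 methyl 4-hydroxybut-2-ynoate
Product: 15 methyl (Z)-4-hydroxy-3-iodobut-2-enoate
Conditions: NaI, AcOH, 70 °C
Reagents that add atoms: sodium iodide, [Na+].[I-]
Why: Hydroiodination by conjugate addition of iodide to the ynoate and anti protonation gives the (Z)-β-iodoenoate, iodine cis to the ester and CH2OH trans, which fixes the later C13=C14 geometry.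

Step 11
Reactants: 15 methyl (Z)-4-hydroxy-3-iodobut-2-enoate
Product: 16 TBDPS ether of 15
Conditions: TBDPSCl, imidazole, DMF, 0 °C → rt
Reagents that add atoms: tert-butyl(chloro)diphenylsilane, CC(C)(C)[Si](Cl)(c1ccccc1)c1ccccc1
Why: Standard silylation of the primary alcohol; the acid-robust tert-butyldiphenylsilyl ether should survive the later ketal hydrolysis and shield the alcohol from base and triflating agent.

Step 12
Reactants: 13 C9-vinyl ketal; 16 TBDPS ether of 15
Product: 18 coupled ketal with complete side chain, via B-alkyl-9-BBN adduct 17 (not isolated)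
Conditions: 9-BBN, THF, rt; then 16, PdCl2(dppf) (5 mol%), AsPh3, Cs2CO3, DMF/H2O, rt
Reagents that add atoms: none
Why: 9-BBN hydroborates the monosubstituted alkene at its terminal carbon, and the B-alkyl Suzuki–Miyaura coupling with the vinyl iodide proceeds with retention of alkene geometry, so C12 ends cis to the ester and the CH2O group trans, as in the target.

Step 13
Reactants: 18 coupled ketal
Product: 19 C8 ketone
Conditions: PPTS, acetone/H2O (10:1), 55 °C
Reagents that add atoms: water, O
Why: Mild acid-catalysed acetal hydrolysis of the dioxolane frees the C8 ketone without touching the two silyl ethers or the enoate.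

Step 14
Reactants: 19 C8 ketone
Product: 21 C7=C8 enol triflate, via potassium enolate 20 (not isolated)
Conditions: KN(SiMe3)2 (1.05 equiv), THF, −78 °C; then N-(5-chloropyridin-2-yl)bis(trifluoromethanesulfonimide), −78 °C
Reagents that add atoms: N-(5-chloropyridin-2-yl)bis(trifluoromethanesulfonimide), FC(F)(F)S(=O)(=O)N(c1ccc(Cl)cn1)S(=O)(=O)C(F)(F)F
Why: Kinetic enolate formation by one equivalent of the bulky amide at −78 °C should occur at the C7 methylene (C9 is a methine beside the quaternary C10, and the ketone is kinetically far more acidic than the γ-hydrogens of the enoate), and O-triflation at −78 °C traps the enolate before the C6 silyloxide can be eliminated, fixing the alkene at C7=C8.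

Step 15
Reactants: 21 C7=C8 enol triflate
Product: 22 bis-silylated enal
Conditions: Pd(PPh3)4 (5 mol%), LiCl, CO (1 atm), Bu3SnH (slow addition), THF, 50 °C
Reagents that add atoms: carbon monoxide, [C-]#[O+]
Why: Palladium-catalysed reductive carbonylation of the enol triflate (oxidative addition, CO insertion, hydride transfer from tin to the acylpalladium) gives the α,β-unsaturated aldehyde directly, and silyl ethers and the β,β-disubstituted enoate are tolerated.

Step 16
Reactants: 22 bis-silylated enal
Product: 23 6,16-diol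
Conditions: HF·pyridine, pyridine/THF, 0 °C → rt
Reagents that add atoms: none
Why: Fluoride-mediated desilylation with buffered HF·pyridine cleaves both silyl ethers, and the freed CH2OH cannot lactonise because it is trans to the ester.

Step 17
Reactants: 23 6,16-diol
Product: 24 target CNP0134813.1
Conditions: acetic formic anhydride (1.1 equiv), pyridine, CH2Cl2, −40 °C
Reagents that add atoms: acetic formic anhydride, CC(=O)OC=O
Why: Selective O-formylation of the primary allylic alcohol with one equivalent of the mixed anhydride at low temperature, the secondary C6 alcohol being shielded by C5 and the C4 gem-dimethyl group; the formate is introduced after the last palladium step because allylic formates are reduced by zerovalent palladium.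

## Compound list

1 | dihydro-β-ionone, 4-(2,6,6-trimethylcyclohex-1-en-1-yl)butan-2-one | CC(=O)CCC1=C(C)CCCC1(C)C | starting material
2 | methyl 3-oxo-5-(2,6,6-trimethylcyclohex-1-en-1-yl)pentanoate | COC(=O)CC(=O)CCC1=C(C)CCCC1(C)C | intermediate
3 | (+)-8-phenylmenthol, (1S,2R,5S)-5-methyl-2-(2-phenylpropan-2-yl)cyclohexan-1-ol | C[C@H]1CC[C@@H]([C@H](C1)O)C(C)(C)c1ccccc1 | starting material
4 | (1S,2R,5S)-5-methyl-2-(2-phenylpropan-2-yl)cyclohexyl 3-oxo-5-(2,6,6-trimethylcyclohex-1-en-1-yl)pentanoate | C[C@H]1CC[C@@H]([C@H](C1)OC(=O)CC(=O)CCC2=C(C)CCCC2(C)C)C(C)(C)c1ccccc1 | intermediate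
5 | cyclised tertiary radical: C9–C10 bond formed, unpaired electron on C5 (C4a of the decalin), C9 and C10 as in 6 | C[C@H]1CC[C@@H]([C@H](C1)OC(=O)[C@@H]2C(=O)CC[C]3C(C)(C)CCC[C@@]23C)C(C)(C)c1ccccc1 | intermediate (not isolated)
6 | (1S,2R,5S)-8-phenylmenthyl (1S,8aS)-5,5,8a-trimethyl-2-oxo-1,2,3,5,6,7,8,8a-octahydronaphthalene-1-carboxylate (ester cis to the 8a-methyl; alkene C4=C4a) | C[C@H]1CC[C@@H]([C@H](C1)OC(=O)[C@@H]2C(=O)CC=C3C(C)(C)CCC[C@@]23C)C(C)(C)c1ccccc1 | intermediate
7 | (1S,2R,5S)-8-phenylmenthyl (1'S,8a'S)-5',5',8a'-trimethyl-3',5',6',7',8',8a'-hexahydro-1'H-spiro[1,3-dioxolane-2,2'-naphthalene]-1'-carboxylate | C[C@H]1CC[C@@H]([C@H](C1)OC(=O)[C@@H]2C3(OCCO3)CC=C4C(C)(C)CCC[C@@]24C)C(C)(C)c1ccccc1 | intermediate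
8 | alkylborane from 7: BH2 on C4' (labdane C6) and H on C4a', both on the face opposite the 8a'-methyl | C[C@H]1CC[C@@H]([C@H](C1)OC(=O)[C@@H]2C3(OCCO3)C[C@@H](B)[C@@H]4C(C)(C)CCC[C@@]24C)C(C)(C)c1ccccc1 | intermediate (not isolated)
9 | (1S,2R,5S)-8-phenylmenthyl (1'S,4'R,4a'R,8a'R)-4'-hydroxy-5',5',8a'-trimethyloctahydro-1'H-spiro[1,3-dioxolane-2,2'-naphthalene]-1'-carboxylate (OH cis to H-4a', trans to the 8a'-methyl) | C[C@H]1CC[C@@H]([C@H](C1)OC(=O)[C@@H]2C3(OCCO3)C[C@@H](O)[C@@H]4C(C)(C)CCC[C@@]24C)C(C)(C)c1ccccc1 | intermediate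
10 | 4'-O-tert-butyldimethylsilyl ether of 9, (1'S,4'R,4a'R,8a'R) | C[C@H]1CC[C@@H]([C@H](C1)OC(=O)[C@@H]2C3(OCCO3)C[C@@H](O[Si](C)(C)C(C)(C)C)[C@@H]4C(C)(C)CCC[C@@]24C)C(C)(C)c1ccccc1 | intermediate
11 | [(1'R,4'R,4a'R,8a'R)-4'-(tert-butyldimethylsilyloxy)-5',5',8a'-trimethyloctahydro-1'H-spiro[1,3-dioxolane-2,2'-naphthalen]-1'-yl]methanol | OC[C@@H]1C2(OCCO2)C[C@@H](O[Si](C)(C)C(C)(C)C)[C@@H]3C(C)(C)CCC[C@@]13C | intermediate
12 | (1'R,4'R,4a'R,8a'R)-4'-(tert-butyldimethylsilyloxy)-5',5',8a'-trimethyloctahydro-1'H-spiro[1,3-dioxolane-2,2'-naphthalene]-1'-carbaldehyde | O=C[C@@H]1C2(OCCO2)C[C@@H](O[Si](C)(C)C(C)(C)C)[C@@H]3C(C)(C)CCC[C@@]13C | intermediate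
13 | tert-butyl{[(1'S,4'R,4a'R,8a'R)-1'-ethenyl-5',5',8a'-trimethyloctahydro-1'H-spiro[1,3-dioxolane-2,2'-naphthalen]-4'-yl]oxy}dimethylsilane | C=C[C@@H]1C2(OCCO2)C[C@@H](O[Si](C)(C)C(C)(C)C)[C@@H]3C(C)(C)CCC[C@@]13C | intermediate
14 | methyl 4-hydroxybut-2-ynoate | COC(=O)C#CCO | starting material
15 | methyl (Z)-4-hydroxy-3-iodobut-2-enoate | COC(=O)/C=C(\I)CO | intermediate
16 | methyl (Z)-4-(tert-butyldiphenylsilyloxy)-3-iodobut-2-enoate | COC(=O)/C=C(\I)CO[Si](c1ccccc1)(c1ccccc1)C(C)(C)C | intermediate
17 | B-alkyl-9-borabicyclo[3.3.1]nonane from 13 (boron on C12) | C1CCC2CCCC1B2CC[C@@H]3C4(OCCO4)C[C@@H](O[Si](C)(C)C(C)(C)C)[C@@H]5C(C)(C)CCC[C@@]35C | intermediate (not isolated)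
18 | methyl (2E)-3-[(tert-butyldiphenylsilyloxy)methyl]-5-[(1'S,4'R,4a'R,8a'R)-4'-(tert-butyldimethylsilyloxy)-5',5',8a'-trimethyloctahydro-1'H-spiro[1,3-dioxolane-2,2'-naphthalen]-1'-yl]pent-2-enoate | COC(=O)/C=C(\CC[C@@H]1C2(OCCO2)C[C@@H](O[Si](C)(C)C(C)(C)C)[C@@H]3C(C)(C)CCC[C@@]13C)CO[Si](c1ccccc1)(c1ccccc1)C(C)(C)C | intermediate
19 | methyl (2E)-3-[(tert-butyldiphenylsilyloxy)methyl]-5-[(1S,4R,4aR,8aR)-4-(tert-butyldimethylsilyloxy)-5,5,8a-trimethyl-2-oxodecahydronaphthalen-1-yl]pent-2-enoate | COC(=O)/C=C(\CC[C@@H]1C(=O)C[C@@H](O[Si](C)(C)C(C)(C)C)[C@@H]2C(C)(C)CCC[C@@]12C)CO[Si](c1ccccc1)(c1ccccc1)C(C)(C)C | intermediate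
20 | potassium C7=C8 enolate of 19 | COC(=O)/C=C(\CC[C@@H]1C([O-])=C[C@@H](O[Si](C)(C)C(C)(C)C)[C@@H]2C(C)(C)CCC[C@@]12C)CO[Si](c1ccccc1)(c1ccccc1)C(C)(C)C.[K+] | intermediate (not isolated)
21 | methyl (2E)-3-[(tert-butyldiphenylsilyloxy)methyl]-5-[(1S,4S,4aR,8aR)-4-(tert-butyldimethylsilyloxy)-5,5,8a-trimethyl-2-(trifluoromethylsulfonyloxy)-1,4,4a,5,6,7,8,8a-octahydronaphthalen-1-yl]pent-2-enoate | COC(=O)/C=C(\CC[C@@H]1C(OS(=O)(=O)C(F)(F)F)=C[C@@H](O[Si](C)(C)C(C)(C)C)[C@@H]2C(C)(C)CCC[C@@]12C)CO[Si](c1ccccc1)(c1ccccc1)C(C)(C)C | intermediate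
22 | methyl (2E)-3-[(tert-butyldiphenylsilyloxy)methyl]-5-[(1S,4R,4aR,8aS)-4-(tert-butyldimethylsilyloxy)-2-formyl-5,5,8a-trimethyl-1,4,4a,5,6,7,8,8a-octahydronaphthalen-1-yl]pent-2-enoate | COC(=O)/C=C(\CC[C@@H]1C(C=O)=C[C@@H](O[Si](C)(C)C(C)(C)C)[C@@H]2C(C)(C)CCC[C@@]12C)CO[Si](c1ccccc1)(c1ccccc1)C(C)(C)C | intermediate
23 | methyl (2E)-5-[(1S,4R,4aR,8aS)-2-formyl-4-hydroxy-5,5,8a-trimethyl-1,4,4a,5,6,7,8,8a-octahydronaphthalen-1-yl]-3-(hydroxymethyl)pent-2-enoate | COC(=O)/C=C(\CC[C@@H]1C(C=O)=C[C@@H](O)[C@@H]2C(C)(C)CCC[C@@]12C)CO | intermediate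
24 | CNP0134813.1, methyl (2E)-5-[(1S,4R,4aR,8aS)-2-formyl-4-hydroxy-5,5,8a-trimethyl-1,4,4a,5,6,7,8,8a-octahydronaphthalen-1-yl]-3-[(formyloxy)methyl]pent-2-enoate (labdane numbering 5R,6R,9S,10S) | COC(=O)/C=C(\CC[C@@H]1C(C=O)=C[C@@H](O)[C@@H]2C(C)(C)CCC[C@@]12C)COC=O | target

## Step count and risks

Total step count: 17. Longest linear sequence: 15 (steps 1–9 and 12–17; steps 10–11 make the side-chain fragment).

Steps most likely to fail:

Step 3. The auxiliary may discriminate the two faces of the chelated C9 radical poorly on this tetrasubstituted acceptor, so that the wrong C10 configuration is formed alongside the right one. The fallback sets out from 2 and comes back at 6, replacing induction by resolution. The methyl ester 2 would be cyclised without auxiliary (Mn(OAc)3·2H2O, Cu(OAc)2·H2O, AcOH, rt) to the racemic bicyclic methyl β-keto ester F1. Transesterification of F1 with 3 (DMAP, toluene, reflux) should give 6 together with the diastereomeric ester of the enantiomeric acid F2. The two would be separated by chromatography or crystallisation, and 6 re-enters at step 4.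

Step 5. Hydroboration of the trisubstituted alkene beside the C4 gem-dimethyl group may be slow or poorly face-selective. The fallback sets out from 7 and comes back at 9, placing both C5 and C6 under thermodynamic control. Epoxidation (mCPBA, NaHCO3, CH2Cl2) would give the 5,6-epoxide F3. BF3·OEt2 (CH2Cl2, −78 °C) should open it at C5 with 1,2-hydride shift from C6 (Meinwald rearrangement) to the cis-fused 6-ketone F4. DBU (CH2Cl2, rt) would epimerise C5 to the trans-fused 6-ketone F5. SmI2 in THF/iPrOH is then expected to reduce the ketone to the more stable equatorial alcohol 9.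

Step 14. The C7 enolate may expel the C6 silyloxide by β-elimination, or the base may attack the γ-hydrogens of the side-chain enoate. The fallback sets out from 19 and comes back at 22 without enolate chemistry. Wittig methylenation (Ph3PCH3Br, KOtBu, THF) would give the exocyclic alkene F6. mCPBA should epoxidise this electron-rich 1,1-disubstituted alkene in preference to the enoate, giving the spiro-epoxide F7. Et2Al(tmp) (diethylaluminium 2,2,6,6-tetramethylpiperidide, toluene, 0 °C) is expected to isomerise it, by removal of the less hindered C7 hydrogen, to the C7=C8 allylic alcohol F8. Dess–Martin oxidation of F8 would give 22.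

Further compounds
F1 | step 3 | racemic methyl (1S*,8aS*)-5,5,8a-trimethyl-2-oxo-1,2,3,5,6,7,8,8a-octahydronaphthalene-1-carboxylate (one enantiomer drawn) | COC(=O)[C@@H]1C(=O)CC=C2C(C)(C)CCC[C@@]12C
F2 | step 3 | (1S,2R,5S)-8-phenylmenthyl (1R,8aR)-5,5,8a-trimethyl-2-oxo-1,2,3,5,6,7,8,8a-octahydronaphthalene-1-carboxylate (diastereomer of 6) | C[C@H]1CC[C@@H]([C@H](C1)OC(=O)[C@H]2C(=O)CC=C3C(C)(C)CCC[C@]23C)C(C)(C)c1ccccc1
F3 | step 5 | 5,6-epoxide of 7, oxygen on the face opposite the C10 methyl | C[C@H]1CC[C@@H]([C@H](C1)OC(=O)[C@@H]2C5(OCCO5)C[C@H]3O[C@]34C(C)(C)CCC[C@@]24C)C(C)(C)c1ccccc1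
F4 | step 5 | cis-fused 6-ketone (H-5 cis to the C10 methyl), C8 ketal, C9 ester | C[C@H]1CC[C@@H]([C@H](C1)OC(=O)[C@@H]2C5(OCCO5)CC(=O)[C@H]4C(C)(C)CCC[C@@]24C)C(C)(C)c1ccccc1
F5 | step 5 | trans-fused 6-ketone (H-5 trans to the C10 methyl), C8 ketal, C9 ester | C[C@H]1CC[C@@H]([C@H](C1)OC(=O)[C@@H]2C5(OCCO5)CC(=O)[C@@H]4C(C)(C)CCC[C@@]24C)C(C)(C)c1ccccc1
F6 | step 14 | 8-methylidene analogue of 19 (C8=CH2) | COC(=O)/C=C(\CC[C@@H]1C(=C)C[C@@H](O[Si](C)(C)C(C)(C)C)[C@@H]2C(C)(C)CCC[C@@]12C)CO[Si](c1ccccc1)(c1ccccc1)C(C)(C)C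
F7 | step 14 | spiro-epoxide of F6 at C8, oxygen on the face opposite the C10 methyl | COC(=O)/C=C(\CC[C@@H]1[C@]3(CO3)C[C@@H](O[Si](C)(C)C(C)(C)C)[C@@H]2C(C)(C)CCC[C@@]12C)CO[Si](c1ccccc1)(c1ccccc1)C(C)(C)C
F8 | step 14 | C7=C8 allylic alcohol (CH2OH on C8), both silyl ethers in place | COC(=O)/C=C(\CC[C@@H]1C(CO)=C[C@@H](O[Si](C)(C)C(C)(C)C)[C@@H]2C(C)(C)CCC[C@@]12C)CO[Si](c1ccccc1)(c1ccccc1)C(C)(C)C
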